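**Retrosynthetic overview**
- The last step only frees the C3' carboxylic acid from its benzyl ester; the depside ester bond is formed early, on but-2-ynoic acid and the free O-4 of ring A, before ring B exists.
- Feature used: in ring B (the benzoyl ring), C1' (bearing the depside carbonyl) and C6' (bearing CH3) are the α- and β-alkyne carbons of that but-2-ynoate. C2' (OH), C3' (CO2H), C4' (OMe) and C5' (H) are the four carbons of a silyl ketene acetal diene made from a 1-methoxyethylidene malonate. The disconnections are C1'–C2' and C5'–C6'.
- Ring order: ring A is bought as methyl 2,4-dihydroxy-3,6-dimethylbenzoate; ring B is closed last by [4+2] addition and loss of benzyl alcohol.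

Key step: step 4

Remark on the chemistry: the diene is used crude as a mixture of ketene acetal geometries, which is irrelevant because that carbon becomes aromatic C2'. The cycloadduct has one transient, racemic ketal stereocenter that is erased on aromatization. The target has no stereocenter.

**Step 1**
Reactants: 1 dibenzyl malonate; 2 trimethyl orthoacetate
Product: 3 dibenzyl 2-(1-methoxyethylidene)malonate
Conditions: 2 (3 equiv, neat), Ac2O (2 equiv), ZnCl2 (cat.), 120 °C, MeOAc distilled off
Reagents that add atoms: none
Why: Orthoester condensation of an active methylene compound, in which the dimethoxycarbenium ion generated from 2 by ZnCl2/Ac2O is attacked by the malonate enol and two methanol units are lost and trapped as methyl acetate, as in the preparation of alkoxyalkylidene malonates.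

**Step 2**
Reactants: 3 dibenzyl 2-(1-methoxyethylidene)malonate
Product: 5 benzyl 2-[(benzyloxy)(trimethylsilyloxy)methylidene]-3-methoxybut-3-enoate, via lithium dienolate 4 (not isolated)
Conditions: LiN(iPr)2 (LDA, commercial solution, 1.1 equiv), THF, −78 °C; then Me3SiCl (1.3 equiv), −78 °C to rt; pentane extraction under argon, used crude
Reagents that add atoms: chlorotrimethylsilane C[Si](C)(C)Cl
Why: γ-Deprotonation of the vinylogous carbonate gives the cross-conjugated dienolate 4, which should be silylated on oxygen, the standard preparation of Brassard-type 1-alkoxy-1-silyloxy dienes from 3-alkoxy-2-enoates.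

**Step 3**
Reactants: 6 but-2-ynoic acid; 7 methyl 2,4-dihydroxy-3,6-dimethylbenzoate
Product: 8 methyl 4-(but-2-ynoyloxy)-2-hydroxy-3,6-dimethylbenzoate
Conditions: DCC (1.1 equiv), DMAP (5 mol %), CH2Cl2, 0 °C to rt
Reagents that add atoms: none
Why: Steglich esterification, expected to acylate the 4-hydroxyl selectively because the 2-hydroxyl is hydrogen-bonded to the methyl ester and flanked by two substituents.

**Step 4**
Reactants: 8 methyl 4-(but-2-ynoyloxy)-2-hydroxy-3,6-dimethylbenzoate; 5 benzyl 2-[(benzyloxy)(trimethylsilyloxy)methylidene]-3-methoxybut-3-enoate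
Product: 12 methyl 4-{[3-(benzyloxycarbonyl)-2-hydroxy-4-methoxy-6-methylbenzoyl]oxy}-2-hydroxy-3,6-dimethylbenzoate, via ring A silyl ether 9 (not isolated), via cyclohexadiene cycloadduct 10 (not isolated), via bis-silyl depside 11 (not isolated)
Conditions: N,O-bis(trimethylsilyl)acetamide (1.5 equiv), PhMe, 60 °C; then 5 (2.5 equiv), 110 °C, sealed tube; then 1 M HCl, THF, rt
Reagents that add atoms: none
Why: Proposed new method: a ketene acetal diene bearing a 2-benzyloxycarbonyl group has not been shown to annulate an aryl but-2-ynoate; the closest known reaction type is the Diels–Alder benzannulation of Brassard- and Chan-type 1-alkoxy-1-silyloxy-1,3-dienes with acetylenic esters, which gives salicylates after loss of alcohol. N,O-Bis(trimethylsilyl)acetamide first caps the chelated ring A hydroxyl as 9, so that no acidic proton can quench the diene. The CH2 terminus of 5, made nucleophilic by the methoxyl and the two acetal oxygens, bonds to the methyl-bearing β-carbon of the ynoate and the acetal carbon bonds to the α-carbon, in an asynchronous [4+2] cycloaddition or a Michael addition followed by Claisen-type ring closure of the same orientation, so that C5'–C6' and C1'–C2' form and ring B closes as the six-membered 1,4-cyclohexadiene 10 in an intermolecular two-bond [4+2] mode. The mixed benzyl silyl ketal of 10 then loses benzyl alcohol by 1,4-elimination with the ring CH2, which aromatizes ring B to 11, and dilute acid removes both trimethylsilyl groups. The ketal carbon of 10 is a transient racemic stereocenter that becomes aromatic C2', so no stereocontrol is needed. The step needs regioselectivity only, which the polarity match between the donor-substituted diene terminus and the electrophilic β-carbon of the aryl ynoate secures, while the equivalence of the two malonate esters allows a single ring and a C2' benzyl ether from the alternative loss of silanol would converge in step 5.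

**Step 5**
Reactants: 12 methyl 4-{[3-(benzyloxycarbonyl)-2-hydroxy-4-methoxy-6-methylbenzoyl]oxy}-2-hydroxy-3,6-dimethylbenzoate
Product: 13 3-[(3-hydroxy-4-methoxycarbonyl-2,5-dimethylphenoxy)carbonyl]-2-hydroxy-6-methoxy-4-methylbenzoic acid (target)
Conditions: H2 (1 atm), 10% Pd/C, EtOAc, rt
Reagents that add atoms: none
Why: Hydrogenolysis of the benzyl ester C–O bond over palladium should leave the methyl ester, the aryl ester link and both arenes untouched and would also cleave any C2' benzyl ether carried over from step 4.

**Compound list**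
1 | dibenzyl malonate | O=C(CC(=O)OCc1ccccc1)OCc1ccccc1 | starting material
2 | trimethyl orthoacetate | CC(OC)(OC)OC | starting material
3 | dibenzyl 2-(1-methoxyethylidene)malonate | COC(C)=C(C(=O)OCc1ccccc1)C(=O)OCc1ccccc1 | intermediate
4 | lithium dienolate of 3 (γ-deprotonated, not isolated) | C=C(OC)C(C(=O)OCc1ccccc1)=C(OCc1ccccc1)[O-].[Li+] | intermediate
5 | benzyl 2-[(benzyloxy)(trimethylsilyloxy)methylidene]-3-methoxybut-3-enoate (either geometry) | C=C(OC)C(C(=O)OCc1ccccc1)=C(OCc1ccccc1)O[Si](C)(C)C | intermediate
6 | but-2-ynoic acid | CC#CC(=O)O | starting material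
7 | methyl 2,4-dihydroxy-3,6-dimethylbenzoate | COC(=O)c1c(C)cc(O)c(C)c1O | starting material
8 | methyl 4-(but-2-ynoyloxy)-2-hydroxy-3,6-dimethylbenzoate | COC(=O)c1c(C)cc(OC(=O)C#CC)c(C)c1O | intermediate
9 | methyl 4-(but-2-ynoyloxy)-3,6-dimethyl-2-(trimethylsilyloxy)benzoate (not isolated) | COC(=O)c1c(C)cc(OC(=O)C#CC)c(C)c1O[Si](C)(C)C | intermediate
10 | 1,4-cyclohexadiene cycloadduct of 5 and 9, racemic at the ketal carbon (not isolated) | COC(=O)c1c(C)cc(OC(=O)C2=C(C)CC(OC)=C(C(=O)OCc3ccccc3)C2(OCc4ccccc4)O[Si](C)(C)C)c(C)c1O[Si](C)(C)C | intermediate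
11 | methyl 4-{[3-(benzyloxycarbonyl)-4-methoxy-6-methyl-2-(trimethylsilyloxy)benzoyl]oxy}-3,6-dimethyl-2-(trimethylsilyloxy)benzoate (not isolated) | COC(=O)c1c(C)cc(OC(=O)c2c(C)cc(OC)c(C(=O)OCc3ccccc3)c2O[Si](C)(C)C)c(C)c1O[Si](C)(C)C | intermediate
12 | methyl 4-{[3-(benzyloxycarbonyl)-2-hydroxy-4-methoxy-6-methylbenzoyl]oxy}-2-hydroxy-3,6-dimethylbenzoate | COC(=O)c1c(C)cc(OC(=O)c2c(C)cc(OC)c(C(=O)OCc3ccccc3)c2O)c(C)c1O | intermediate
13 | 3-[(3-hydroxy-4-methoxycarbonyl-2,5-dimethylphenoxy)carbonyl]-2-hydroxy-6-methoxy-4-methylbenzoic acid | COC(=O)c1c(C)cc(OC(=O)c2c(C)cc(OC)c(C(=O)O)c2O)c(C)c1O | target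

**Step count**
Total steps: 5. Longest linear sequence: 4 steps (steps 1, 2, 4, 5).

**Steps most likely to fail**

1. Step 4 (proposed new method). The ester-bearing diene may add too slowly to the β-methyl ynoate. At 110 °C it may instead decompose, be protonated or undergo silyl migration, and the diene terminus may attack the aryl ester carbonyl instead of the alkyne.
Fallback (known chemistry, ring B taken from an arene and joined by classical depside esterification): it sets out from ring A phenol 7 and comes back at 12. Commercial 2,6-dihydroxy-4-methylbenzoic acid (Cc1cc(O)c(C(=O)O)c(O)c1) is benzylated on the carboxylate with benzyl bromide and KHCO3 in DMF to give benzyl 2,6-dihydroxy-4-methylbenzoate F1. Rieche formylation (Cl2CHOMe, TiCl4, CH2Cl2, −78 to 0 °C) at one of the two equivalent free positions gives benzyl 3-formyl-2,6-dihydroxy-4-methylbenzoate F2. MeI (1 equiv) and K2CO3 in acetone should methylate the less chelated hydroxyl para to the aldehyde, giving benzyl 3-formyl-2-hydroxy-6-methoxy-4-methylbenzoate F3. Pinnick oxidation (NaClO2, NaH2PO4, 2-methyl-2-butene, tBuOH/H2O) gives 3-(benzyloxycarbonyl)-2-hydroxy-4-methoxy-6-methylbenzoic acid F4. This acid is condensed with 7 by trifluoroacetic anhydride in toluene at rt to give 12, which goes on to step 5.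

2. Step 2. The amide base may add in conjugate fashion or attack a benzyl ester instead of removing the γ-proton, and the trimethylsilyl ketene acetal may hydrolyse during isolation.
Fallback (soft enolization to a more robust, isolable silyl diene): it sets out from 3 and comes back at 12. Treatment of 3 with tBuMe2SiOSO2CF3 and Et3N in Et2O at 0 °C gives benzyl 2-[(benzyloxy)(tert-butyldimethylsilyloxy)methylidene]-3-methoxybut-3-enoate F5, which tolerates filtration through deactivated silica. F5 is heated with ring A silyl ether 9 as in step 4 to give the tert-butyldimethylsilyl cyclohexadiene cycloadduct F6, which loses benzyl alcohol to the ring B tert-butyldimethylsilyl, ring A trimethylsilyl depside F7. Et3N·3HF in THF then removes both silyl groups to give 12.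

3. Step 1. Methanol set free at 120 °C over ZnCl2 may exchange benzyl for methyl esters, and the orthoacetate may condense incompletely or be diverted to ketene acetal.
Fallback (acylation, then enol O-methylation): it sets out from 1 and comes back at 3. C-Acylation of 1 with acetyl chloride, MgCl2 and Et3N in MeCN (0 °C to rt) gives dibenzyl 2-acetylmalonate F8. Its enol is O-methylated with (trimethylsilyl)diazomethane in toluene/MeOH at rt to give 3; carbon methylation at the centre flanked by three carbonyls is sterically disfavoured.

**Further compounds**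
F1 | step 4 | benzyl 2,6-dihydroxy-4-methylbenzoate | O=C(OCc1ccccc1)c1c(O)cc(C)cc1O
F2 | step 4 | benzyl 3-formyl-2,6-dihydroxy-4-methylbenzoate | O=Cc1c(C)cc(O)c(C(=O)OCc2ccccc2)c1O
F3 | step 4 | benzyl 3-formyl-2-hydroxy-6-methoxy-4-methylbenzoate | O=Cc1c(C)cc(OC)c(C(=O)OCc2ccccc2)c1O
F4 | step 4 | 3-(benzyloxycarbonyl)-2-hydroxy-4-methoxy-6-methylbenzoic acid | O=C(O)c1c(C)cc(OC)c(C(=O)OCc2ccccc2)c1O
F5 | step 2 | benzyl 2-[(benzyloxy)(tert-butyldimethylsilyloxy)methylidene]-3-methoxybut-3-enoate | C=C(OC)C(C(=O)OCc1ccccc1)=C(OCc1ccccc1)O[Si](C)(C)C(C)(C)C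
F6 | step 2 | tert-butyldimethylsilyl cyclohexadiene cycloadduct of F5 and 9, racemic at the ketal carbon | COC(=O)c1c(C)cc(OC(=O)C2=C(C)CC(OC)=C(C(=O)OCc3ccccc3)C2(OCc4ccccc4)O[Si](C)(C)C(C)(C)C)c(C)c1O[Si](C)(C)C
F7 | step 2 | methyl 4-{[3-(benzyloxycarbonyl)-2-(tert-butyldimethylsilyloxy)-4-methoxy-6-methylbenzoyl]oxy}-3,6-dimethyl-2-(trimethylsilyloxy)benzoate | COC(=O)c1c(C)cc(OC(=O)c2c(C)cc(OC)c(C(=O)OCc3ccccc3)c2O[Si](C)(C)C(C)(C)C)c(C)c1O[Si](C)(C)C
F8 | step 1 | dibenzyl 2-acetylmalonate | CC(=O)C(C(=O)OCc1ccccc1)C(=O)OCc1ccccc1
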